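**Plan**

- Elemane numbering is used: carbocycle C5–C10; C10 carries CH3 (C14) and the vinyl group C1=C2; C5 carries C4(=C3H2)–C15; C7 carries C11 of the γ-lactone C12(=O)–O–C8. The retrosynthesis first takes off the C15 aldehyde oxygen, the O9 angelate, the O6 acetate and C13, then cuts the ring bonds C5–C6 and C9–C10 together.
- The feature that allows this is that the cyclohexane holds two back-to-back homoallylic alcohols, C6(OH)–C5–C4=C3 and C9(OH)–C10–C1=C2, with each oxygen cis to its alkenyl group. This is the retron of a double (Z)-allylboration of a C6–C7–C8–C9 dicarbonyl unit by a C3–C4=C5–C10=C1–C2 bis(boronate).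
- Forward: the achiral (2Z,4Z)-bis(allylboronate) 6 is made from propargyl alcohol in four steps. The C6–C9 unit, with the γ-lactone already closed, comes from (R)-5-(hydroxymethyl)furan-2(5H)-one by trans vinyl addition and ozonolysis.
- The carbocycle is closed in one flask by intermolecular, then intramolecular allylboration, with C9 held at the alcohol oxidation level until the first bond is made. α-Methylenation, O6 acetylation, O9 angeloylation and allylic oxidation of C15 finish the route.
- Stereochemistry: C8 is bought, C7 is relayed from it in the conjugate addition, and C5, C6, C9 and C10 are relayed in the key step by substrate control and by the two Z alkene geometries of 6.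

Key step: step 9

Remark: (R)-5-(hydroxymethyl)furan-2(5H)-one is taken as a catalogue chiral-pool compound; β is the face of the C10 methyl group, α the opposite face.

**Route**

Step 1
Reactants: 1 prop-2-yn-1-ol
Product: 3 (Z)-3-iodo-2-methylprop-2-en-1-ol, via bromomagnesium alkenylmagnesium alkoxide 2 (not isolated)
Conditions: MeMgBr (2.5 equiv), CuI (10 mol %), THF, −10 °C → rt; then I2, −10 °C
Reagents that add atoms: methylmagnesium bromide C[Mg]Br; iodine II
Why: Copper-catalysed anti-carbomagnesiation of the propargylic alkoxide puts methyl on the internal carbon and magnesium on the terminal carbon cis to the CH2O group (five-membered chelate), and iodinolysis with retention should give the Z iodide.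

Step 2
Reactants: 3 (Z)-3-iodo-2-methylprop-2-en-1-ol
Product: 4 (Z)-3-iodo-2-methylprop-2-enal
Conditions: MnO2, CH2Cl2, rt
Reagents that add atoms: none
Why: Heterogeneous allylic alcohol oxidation under neutral conditions should keep the Z geometry of the β-iodoenal, which is used at once.

Step 3
Reactants: 4 (Z)-3-iodo-2-methylprop-2-enal
Product: 5 (1Z,3Z)-1,4-diiodo-2-methylpenta-1,3-diene
Conditions: EtPPh3I, n-BuLi, THF, rt; I2, −78 °C; NaN(SiMe3)2, −78 °C; then 4, −78 → −20 °C
Reagents that add atoms: ethyltriphenylphosphonium iodide CC[P+](c1ccccc1)(c1ccccc1)c1ccccc1.[I-]; iodine II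
Why: Stork–Zhao-type Wittig olefination with the α-iodo ylide Ph3P=C(I)CH3 is expected to give the Z trisubstituted vinyl iodide (iodine cis to the dienyl chain) under kinetic control, the existing Z vinyl iodide being inert.

Step 4
Reactants: 5 (1Z,3Z)-1,4-diiodo-2-methylpenta-1,3-diene
Product: 6 2,2'-[(2Z,4Z)-3,5-dimethylhexa-2,4-diene-1,6-diyl]bis(4,4,5,5-tetramethyl-1,3,2-dioxaborolane)
Conditions: CH2(Bpin)2 (2.6 equiv), Pd(P(t-Bu)3)2 (5 mol %), KOH (aq), 1,4-dioxane, rt
Reagents that add atoms: bis(pinacolatoboryl)methane CC1(C)OB(CB2OC(C)(C)C(C)(C)O2)OC1(C)C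
Why: Twofold Suzuki–Miyaura coupling of the alkenyl iodides with the gem-diborylmethane (one boron is transferred after hydroxide activation, the other stays) goes with retention at sp2 carbon, so both Z geometries should pass into the bis(allylboronate), which should not couple further under these conditions.

Step 5
Reactants: 7 (R)-5-(hydroxymethyl)furan-2(5H)-one
Product: 8 (R)-5-({[tert-butyl(diphenyl)silyl]oxy}methyl)furan-2(5H)-one
Conditions: t-BuPh2SiCl, imidazole, DMF, 0 °C → rt
Reagents that add atoms: tert-butyl(chloro)diphenylsilane CC(C)(C)[Si](Cl)(c1ccccc1)c1ccccc1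
Why: Standard silylation of the primary alcohol gives the bulky C8 substituent that directs the next step.

Step 6
Reactants: 8 (R)-5-({[tert-butyl(diphenyl)silyl]oxy}methyl)furan-2(5H)-one
Product: 9 (4S,5R)-5-({[tert-butyl(diphenyl)silyl]oxy}methyl)-4-vinyloxolan-2-one
Conditions: CH2=CHMgBr (2 equiv), CuI (1 equiv), THF/Me2S, −78 → −40 °C; aq. NH4Cl
Reagents that add atoms: vinylmagnesium bromide C=C[Mg]Br
Why: Conjugate addition of (CH2=CH)2CuMgBr to the butenolide occurs anti to the silyloxymethyl group on C8, which sets C7 trans to C8 by substrate control.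

Step 7
Reactants: 9 (4S,5R)-5-({[tert-butyl(diphenyl)silyl]oxy}methyl)-4-vinyloxolan-2-one
Product: 10 (4S,5R)-5-(hydroxymethyl)-4-vinyloxolan-2-one
Conditions: Bu4NF, AcOH, THF, 0 °C
Reagents that add atoms: none
Why: Buffered fluoride cleaves the silyl ether without opening the γ-lactone or epimerising C7.

Step 8
Reactants: 10 (4S,5R)-5-(hydroxymethyl)-4-vinyloxolan-2-one
Product: 11 (2R,3R)-2-(hydroxymethyl)-5-oxooxolane-3-carbaldehyde
Conditions: O3, CH2Cl2, −78 °C; then PPh3, −78 °C → rt
Reagents that add atoms: ozone [O-][O+]=O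
Why: Ozonolysis of the only alkene with reductive work-up gives the C6 aldehyde while C9 stays at the alcohol oxidation level; the β-acyloxy aldehyde is used crude to avoid elimination.

Step 9
Reactants: 11 (2R,3R)-2-(hydroxymethyl)-5-oxooxolane-3-carbaldehyde; 6 2,2'-[(2Z,4Z)-3,5-dimethylhexa-2,4-diene-1,6-diyl]bis(4,4,5,5-tetramethyl-1,3,2-dioxaborolane)
Product: 15 6β,9α-dihydroxyelema-1,3-dien-12,8α-olide, via O6-borylated mono-adduct 12 (not isolated), via C9 aldehyde 13 (not isolated), via cyclised bis(borate) 14 (not isolated)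
Conditions: 6 (1.1 equiv), 4 Å MS, CH2Cl2, rt; then PhI(OAc)2 (1.2 equiv), TEMPO (10 mol %), rt → 35 °C; aq. N(CH2CH2OH)3 work-up
Reagents that add atoms: none
Why: Proposed new method: a 1,6-diboryl-2,4-diene serves as a double allyl donor toward a 1,4-dicarbonyl unit whose second carbonyl (C9) is kept at the alcohol oxidation level until the first C–C bond exists; the closest known reaction type is the tandem double allylboration of 1,4-dicarbonyl compounds by diene-derived bis(boronates), together with the intramolecular allylboration of (Z)-γ,γ-disubstituted allylboronates and one-pot alcohol oxidation/allylboration. Mechanistically, the less hindered (Z)-γ-monosubstituted 2-methylallyl boronate terminus of 6 adds through a closed six-membered chair transition state to the only aldehyde (C6) of 11, C4=C5 shifting to the C4=C3 isopropenyl group, and nitroxyl-catalysed oxidation then raises C9 to the α-acyloxy aldehyde 13, which is captured by the remaining (Z)-γ,γ-disubstituted allylboronate with shift of C1=C10 to the C1=C2 vinyl group. The cyclohexane ring C5–C10 closes in a 6-exo-trig mode through a second boron-centred chair that is cis-fused to the forming chair carbocycle, the trans-fused lactone holding C7–C11 and C8–O equatorial. C6 is set by the C7 stereocentre (attack anti to the ring carbon C8 with H7 turned toward the Z substituent of the reagent to avoid a syn-pentane contact), C5 by the Z geometry of C4=C5 (O6 and C4 end up cis), C10 by allylic 1,3-strain (H5 eclipses C10=C1 because C2H2B is cis to C5, so C9 arrives on the face that leaves the methyl cis to C4), and C9 by the Z geometry of C1=C10 (O9 cis to vinyl), which coincides with attack anti to the C8–O bond. The step needs site selectivity, that is the right boronate terminus on the right carbonyl, and this is secured by the oxidation level of C9 in 11, by the lower reactivity of the γ,γ-disubstituted terminus in the intermolecular stage, and by the proximity of that terminus in the ring-closing stage.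

Step 10
Reactants: 15 6β,9α-dihydroxyelema-1,3-dien-12,8α-olide
Product: 16 6β,9α-bis(triethylsilyloxy)elema-1,3-dien-12,8α-olide
Conditions: Et3SiOTf (2.6 equiv), 2,6-lutidine, CH2Cl2, −78 → 0 °C
Reagents that add atoms: triethylsilyl trifluoromethanesulfonate CC[Si](CC)(CC)OS(=O)(=O)C(F)(F)F
Why: The silyl triflate silylates both hindered axial alcohols, which keeps O6 (cis to the C11–C12 chain) from acyl migration during the enolate chemistry that follows.

Step 11
Reactants: 16 6β,9α-bis(triethylsilyloxy)elema-1,3-dien-12,8α-olide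
Product: 19 6β,9α-bis(triethylsilyloxy)elema-1,3,11(13)-trien-12,8α-olide, via Mannich base 17 (not isolated), via trimethylammonium iodide 18 (not isolated)
Conditions: LiN(i-Pr)2, THF, −78 °C; Me2N=CH2 I, −78 °C → rt; then MeI, THF/MeOH; aq. NaHCO3
Reagents that add atoms: N,N-dimethylmethyleneiminium iodide C=[N+](C)C.[I-]
Why: Kinetic enolisation of the lactone, Mannich reaction with the iminium salt, N-methylation and base-induced β-elimination of trimethylamine give the exocyclic C11=C13 bond, so the transient C11 centre is lost again.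

Step 12
Reactants: 19 6β,9α-bis(triethylsilyloxy)elema-1,3,11(13)-trien-12,8α-olide
Product: 20 6β,9α-dihydroxyelema-1,3,11(13)-trien-12,8α-olide
Conditions: HF·pyridine, THF, 0 °C → rt
Reagents that add atoms: none
Why: Fluoride-mediated desilylation under weakly acidic conditions frees both alcohols without lactone migration or conjugate addition.

Step 13
Reactants: 20 6β,9α-dihydroxyelema-1,3,11(13)-trien-12,8α-olide
Product: 21 6β-acetoxy-9α-hydroxyelema-1,3,11(13)-trien-12,8α-olide
Conditions: Ac2O (1.1 equiv), pyridine, DMAP (cat.), CH2Cl2, −20 → 0 °C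
Reagents that add atoms: acetic anhydride CC(=O)OC(C)=O
Why: Acylation is expected at O6–H, flanked by two methine carbons, before the neopentyl O9–H that sits between the quaternary C10 and C8.

Step 14
Reactants: 21 6β-acetoxy-9α-hydroxyelema-1,3,11(13)-trien-12,8α-olide
Product: 22 6β-acetoxy-9α-angeloyloxyelema-1,3,11(13)-trien-12,8α-olide
Conditions: angelic acid, 2,4,6-Cl3C6H2COCl, Et3N, toluene, rt; then 21, 80 °C
Reagents that add atoms: angelic acid C/C=C(/C)C(=O)O
Why: Yamaguchi-type acylation through the mixed anhydride, run without a nucleophilic catalyst, should make the hindered O9–H attack the angeloyl carbonyl and avoid Z to E isomerisation to the tiglate.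

Step 15
Reactants: 22 6β-acetoxy-9α-angeloyloxyelema-1,3,11(13)-trien-12,8α-olide
Product: 23 6β-acetoxy-9α-angeloyloxy-15-hydroxyelema-1,3,11(13)-trien-12,8α-olide
Conditions: SeO2 (0.5 equiv), t-BuOOH, CH2Cl2, rt
Reagents that add atoms: tert-butyl hydroperoxide CC(C)(C)OO
Why: SeO2-catalysed allylic hydroxylation (ene reaction, then 2,3-sigmatropic shift) should take the methyl group of the only electron-rich 1,1-disubstituted alkene, since the vinyl group has no allylic hydrogen and the two acrylate-type alkenes are electron-poor.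

Step 16
Reactants: 23 6β-acetoxy-9α-angeloyloxy-15-hydroxyelema-1,3,11(13)-trien-12,8α-olide
Product: 24 6β-acetoxy-9α-angeloyloxy-15-oxoelema-1,3,11(13)-trien-12,8α-olide
Conditions: MnO2, CH2Cl2, rt
Reagents that add atoms: none
Why: MnO2 oxidises the primary allylic alcohol, the only free hydroxyl, to the 2-substituted acrolein without touching the esters or the Z angelate.

**Compound list**

1 | prop-2-yn-1-ol | C#CCO | starting material
2 | bromomagnesium (Z)-3-(bromomagnesio)-2-methylprop-2-en-1-olate (not isolated) | Br[Mg]OC/C(C)=C\[Mg]Br | intermediate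
3 | (Z)-3-iodo-2-methylprop-2-en-1-ol | OC/C(C)=C\I | intermediate
4 | (Z)-3-iodo-2-methylprop-2-enal | O=C/C(C)=C\I | intermediate
5 | (1Z,3Z)-1,4-diiodo-2-methylpenta-1,3-diene | I/C=C(C)\C=C(/I)C | intermediate
6 | 2,2'-[(2Z,4Z)-3,5-dimethylhexa-2,4-diene-1,6-diyl]bis(4,4,5,5-tetramethyl-1,3,2-dioxaborolane) | CC1(C)OB(C/C=C(C)\C=C(/CB2OC(C)(C)C(C)(C)O2)C)OC1(C)C | intermediate
7 | (R)-5-(hydroxymethyl)furan-2(5H)-one | OC[C@@H]1OC(=O)C=C1 | starting material
8 | (R)-5-({[tert-butyl(diphenyl)silyl]oxy}methyl)furan-2(5H)-one | CC(C)(C)[Si](OC[C@@H]1OC(=O)C=C1)(c1ccccc1)c1ccccc1 | intermediate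
9 | (4S,5R)-5-({[tert-butyl(diphenyl)silyl]oxy}methyl)-4-vinyloxolan-2-one (trans) | O=C1C[C@@H](C=C)[C@H](CO[Si](c2ccccc2)(c2ccccc2)C(C)(C)C)O1 | intermediate
10 | (4S,5R)-5-(hydroxymethyl)-4-vinyloxolan-2-one | O=C1C[C@@H](C=C)[C@H](CO)O1 | intermediate
11 | (2R,3R)-2-(hydroxymethyl)-5-oxooxolane-3-carbaldehyde | O=C1C[C@@H](C=O)[C@H](CO)O1 | intermediate
12 | mono-allylation product as O6 pinacol borate: lactone of 11 in which C6 is CH(OBpin) bonded to C5, C5 carrying H, isopropenyl and the (Z)-C(CH3)=CH–CH2Bpin chain; C9 still CH2OH (not isolated) | O=C1C[C@@H]([C@@H](OB2OC(C)(C)C(C)(C)O2)[C@@H](C(C)=C)/C(C)=C\CB2OC(C)(C)C(C)(C)O2)[C@H](CO)O1 | intermediate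
13 | the C9 aldehyde derived from 12 (not isolated) | O=C1C[C@@H]([C@@H](OB2OC(C)(C)C(C)(C)O2)[C@@H](C(C)=C)/C(C)=C\CB2OC(C)(C)C(C)(C)O2)[C@H](C=O)O1 | intermediate
14 | O6,O9-bis(pinacol borate) of diol 15 (not isolated) | C=C[C@]1(C)[C@H](OB3OC(C)(C)C(C)(C)O3)[C@@H]2OC(=O)C[C@H]2[C@@H](OB3OC(C)(C)C(C)(C)O3)[C@H]1C(C)=C | intermediate
15 | 6β,9α-dihydroxyelema-1,3-dien-12,8α-olide (5αH,7αH,8βH; C10 with β-methyl and α-vinyl; trans-fused lactone) | C=C[C@]1(C)[C@H](O)[C@@H]2OC(=O)C[C@H]2[C@@H](O)[C@H]1C(C)=C | intermediate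
16 | 6β,9α-bis(triethylsilyloxy)elema-1,3-dien-12,8α-olide | C=C[C@]1(C)[C@H](O[Si](CC)(CC)CC)[C@@H]2OC(=O)C[C@H]2[C@@H](O[Si](CC)(CC)CC)[C@H]1C(C)=C | intermediate
17 | 13-(dimethylamino)-6β,9α-bis(triethylsilyloxy)-11,13-dihydroelema-1,3-dien-12,8α-olide, C11 epimers (not isolated) | C=C[C@]1(C)[C@H](O[Si](CC)(CC)CC)[C@@H]2OC(=O)C(CN(C)C)[C@H]2[C@@H](O[Si](CC)(CC)CC)[C@H]1C(C)=C | intermediate
18 | N-methylammonium iodide of 17 (not isolated) | C=C[C@]1(C)[C@H](O[Si](CC)(CC)CC)[C@@H]2OC(=O)C(C[N+](C)(C)C)[C@H]2[C@@H](O[Si](CC)(CC)CC)[C@H]1C(C)=C.[I-] | intermediate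
19 | 6β,9α-bis(triethylsilyloxy)elema-1,3,11(13)-trien-12,8α-olide | C=C[C@]1(C)[C@H](O[Si](CC)(CC)CC)[C@@H]2OC(=O)C(=C)[C@H]2[C@@H](O[Si](CC)(CC)CC)[C@H]1C(C)=C | intermediate
20 | 6β,9α-dihydroxyelema-1,3,11(13)-trien-12,8α-olide | C=C[C@]1(C)[C@H](O)[C@@H]2OC(=O)C(=C)[C@H]2[C@@H](O)[C@H]1C(C)=C | intermediate
21 | 6β-acetoxy-9α-hydroxyelema-1,3,11(13)-trien-12,8α-olide | C=C[C@]1(C)[C@H](O)[C@@H]2OC(=O)C(=C)[C@H]2[C@@H](OC(C)=O)[C@H]1C(C)=C | intermediate
22 | 6β-acetoxy-9α-angeloyloxyelema-1,3,11(13)-trien-12,8α-olide | C=C[C@]1(C)[C@H](OC(=O)/C(C)=C\C)[C@@H]2OC(=O)C(=C)[C@H]2[C@@H](OC(C)=O)[C@H]1C(C)=C | intermediate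
23 | 6β-acetoxy-9α-angeloyloxy-15-hydroxyelema-1,3,11(13)-trien-12,8α-olide | C=C[C@]1(C)[C@H](OC(=O)/C(C)=C\C)[C@@H]2OC(=O)C(=C)[C@H]2[C@@H](OC(C)=O)[C@H]1C(=C)CO | intermediate
24 | 6β-acetoxy-9α-angeloyloxy-15-oxoelema-1,3,11(13)-trien-12,8α-olide (CNP0252310.1) | C=C[C@]1(C)[C@H](OC(=O)/C(C)=C\C)[C@@H]2OC(=O)C(=C)[C@H]2[C@@H](OC(C)=O)[C@H]1C(=C)C=O | target

**Step count and risks**

Total: 16 steps. Longest linear sequence: 12 steps (steps 1–4, then 9–16; the branch from 7, steps 5–8 then 9–16, is equally long).

Step 9 (proposed new method) is the most likely to fail. The intermolecular stage may lose site selectivity between the two boronate termini, facial selectivity at C6 may be insufficient, or the oxidant may attack the allylboronate before ring closure. The fallback uses known reactions only and replaces the one-flask oxidation-level staging by protecting-group staging with isolation. It sets out from silyl ether 9, which is ozonised (O3; PPh3) to (2R,3R)-2-({[tert-butyl(diphenyl)silyl]oxy}methyl)-5-oxooxolane-3-carbaldehyde F1. Allylboration of this aldehyde with 6 (toluene, rt; aq. N(CH2CH2OH)3 work-up) gives the isolated and purified O6-free mono-allylation product with C9 still silylated F2, so that regio- and stereoisomers can be removed. Bu4NF/AcOH then frees the primary alcohol to give the O6,O9-diol carrying the (Z)-γ,γ-disubstituted allylboronate F3. Primary-selective TEMPO/PhI(OAc)2 oxidation and gentle warming bring about the known intramolecular allylboration, and the sequence comes back to the route at diol 15.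

Step 14 is the second risk: acylation of the neopentyl axial alcohol may be slow, and forcing conditions may isomerise the angeloyl donor to the E (tigloyl) series. The fallback builds the Z alkene on the ester instead of transferring it. It sets out from 21, which is acylated with 2-[bis(2,2,2-trifluoroethoxy)phosphoryl]propanoyl chloride (pyridine, DMAP) to the O9 2-[bis(2,2,2-trifluoroethoxy)phosphoryl]propanoate of 21 F4. Still–Gennari olefination (KN(SiMe3)2, 18-crown-6, THF, −78 °C; CH3CHO) should then give the Z ester, and the sequence comes back at 22.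

Step 15 is the third risk: the ene reaction may also take the hindered allylic methine C5–H, conversion may be low, or other alkenes may be oxidised on this polyfunctional substrate. The fallback sets out from 22 and uses an ene-type allylic chlorination (Ca(OCl)2, solid CO2, CH2Cl2/H2O, 0 °C), which is selective for the electron-rich isopropenyl group, to give 6β-acetoxy-9α-angeloyloxy-15-chloroelema-1,3,11(13)-trien-12,8α-olide F5. Kornblum-type oxidation with Me3NO in DMSO then gives the enal directly, so the sequence comes back at 24 and bypasses 23.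

Further compounds
F1 | step 9 | (2R,3R)-2-({[tert-butyl(diphenyl)silyl]oxy}methyl)-5-oxooxolane-3-carbaldehyde | O=C1C[C@@H](C=O)[C@H](CO[Si](c2ccccc2)(c2ccccc2)C(C)(C)C)O1
F2 | step 9 | O6-free mono-allylation product with C9 still silylated (12 with OH on C6 and CH2OSi-t-BuPh2 on C8) | O=C1C[C@@H]([C@@H](O)[C@@H](C(C)=C)/C(C)=C\CB2OC(C)(C)C(C)(C)O2)[C@H](CO[Si](c2ccccc2)(c2ccccc2)C(C)(C)C)O1
F3 | step 9 | O6,O9-diol carrying the (Z)-γ,γ-disubstituted allylboronate (12 with OH on C6) | O=C1C[C@@H]([C@@H](O)[C@@H](C(C)=C)/C(C)=C\CB2OC(C)(C)C(C)(C)O2)[C@H](CO)O1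
F4 | step 14 | O9 2-[bis(2,2,2-trifluoroethoxy)phosphoryl]propanoate of 21 | C=C[C@]1(C)[C@H](OC(=O)C(C)P(=O)(OCC(F)(F)F)OCC(F)(F)F)[C@@H]2OC(=O)C(=C)[C@H]2[C@@H](OC(C)=O)[C@H]1C(C)=C
F5 | step 15 | 6β-acetoxy-9α-angeloyloxy-15-chloroelema-1,3,11(13)-trien-12,8α-olide | C=C[C@]1(C)[C@H](OC(=O)/C(C)=C\C)[C@@H]2OC(=O)C(=C)[C@H]2[C@@H](OC(C)=O)[C@H]1C(=C)CCl
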